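**Plan**

- Retrosynthesis: first the ester bond at the oxygen on C3 is cut (trans alcohol plus (Z)-2-(acetoxymethyl)but-2-enoic acid). Then the aryl ether bond O1–C7a and the C2–C3 bond are cut together, which leaves 5-acetyl-2-fluorobenzaldehyde and a three-carbon allylboronate that carries O1 as a silyl enol ether.
- Forward: aldehyde, boronate and acid are made separately. One flask operation joins C2 to C3 and then closes the only new ring, O1–C2–C3–C3a–C7a, onto the preformed benzene ring. The acid is attached last.
- Enabling feature: the acetyl group on C5 is para to C7a, so a fluorine on C7a is open to SNAr by the oxygen on C2, while C3, ortho to C7a, starts as a formyl carbon. The ring size lets only the C2 oxygen reach C7a.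
- Stereochemistry: C3 comes from a chiral phosphoric acid (Re face of the formyl group). C2 is set relative to C3 by the E enol ether geometry in a chair transition state (anti adduct = trans ring). The Z alkene of the side chain comes from (Z)-2-iodobut-2-enal by stereoretentive carbonylation. The esterification touches neither centre.

Key step: step 4

Remark: the facial preference of the (R)-phosphoric acid is carried over from its Re-face selectivity with benzaldehyde; the descriptor at the carbinol carbon reads S here only because C2 outranks the aryl group.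

Step 1
Reactants: 1 5-bromo-2-fluorobenzaldehyde
Product: 3 5-acetyl-2-fluorobenzaldehyde, via enol ether 2 (not isolated)
Conditions: tributyl(1-ethoxyethenyl)stannane, PdCl2(PPh3)2 (3 mol%), toluene, 100 °C; then 1 M HCl, THF, rt
Reagents that add atoms: tributyl(1-ethoxyethenyl)stannane CCCC[Sn](CCCC)(CCCC)C(=C)OCC; water O
Why: Stille coupling at the C–Br bond (the C–F bond and the aldehyde are inert to zerovalent palladium under neutral conditions) should give the aryl enol ether, which dilute acid hydrolyses to the methyl ketone.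

Step 2
Reactants: 4 tert-butyldimethyl(prop-2-yn-1-yloxy)silane
Product: 5 tert-butyldimethyl{[(2E)-2-methyl-3-(4,4,5,5-tetramethyl-1,3,2-dioxaborolan-2-yl)prop-2-en-1-yl]oxy}silane
Conditions: bis(pinacolato)diboron, MeI, CuCl (10 mol%), Xantphos (10 mol%), NaOtBu, THF, rt
Reagents that add atoms: bis(pinacolato)diboron CC1(C)OB(OC1(C)C)B1OC(C)(C)C(C)(C)O1; iodomethane CI
Why: Copper-catalysed carboboration of a terminal alkyne: syn borylcupration places boron on the terminal carbon and the alkenylcopper is methylated with retention, so the methyl group ends on the internal carbon.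

Step 3
Reactants: 5 tert-butyldimethyl{[(2E)-2-methyl-3-(4,4,5,5-tetramethyl-1,3,2-dioxaborolan-2-yl)prop-2-en-1-yl]oxy}silane
Product: 6 tert-butyldimethyl{[(1E)-2-methyl-3-(4,4,5,5-tetramethyl-1,3,2-dioxaborolan-2-yl)prop-1-en-1-yl]oxy}silane
Conditions: [Ir(cod)(PPh2Me)2]PF6 (3 mol%, pre-activated with H2), THF, rt
Reagents that add atoms: none
Why: Iridium-hydride-catalysed 1,3-hydrogen shift of an allyl silyl ether to a silyl enol ether (alkene transposition); the C–H bond next to oxygen is broken, the siloxy group should take the syn position of the π-allyl hydride beside the central methyl group, and return of hydrogen to the boron-bearing carbon should then give the E enol ether (oxygen trans to CH2B), with enol ether conjugation as the driving force.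

Step 4
Reactants: 3 5-acetyl-2-fluorobenzaldehyde; 6 tert-butyldimethyl{[(1E)-2-methyl-3-(4,4,5,5-tetramethyl-1,3,2-dioxaborolan-2-yl)prop-1-en-1-yl]oxy}silane
Product: 10 1-[(2R,3S)-3-hydroxy-2-(prop-1-en-2-yl)-2,3-dihydro-1-benzofuran-5-yl]ethan-1-one, via borate adduct 7 (not isolated), via ammonium alkoxide 8 (not isolated), via boryl ether 9 (not isolated)
Conditions: (R)-3,3'-bis(2,4,6-triisopropylphenyl)-1,1'-binaphthyl-2,2'-diyl hydrogen phosphate (5 mol%), 4 Å molecular sieves, toluene, −40 °C; then Bu4NF (3 equiv), THF, −40 °C to rt; aq. NH4Cl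
Reagents that add atoms: none
Why: The phosphoric acid binds the boronate (P–OH to a pinacol oxygen, P=O to the formyl hydrogen) and the aldehyde reacts through a chair Zimmerman–Traxler transition state, the closest known reaction type being the chiral phosphoric acid-catalysed γ-alkoxy- and γ-siloxy-allylboration of aryl aldehydes; fluoride then frees the oxygen on C2, which attacks the C–F carbon in an intramolecular SNAr reaction through a Meisenheimer adduct stabilised by the para acetyl group. The five-membered ring closes by 5-exo-trig addition–elimination at the aromatic carbon, and only the oxygen on C2 can do this because the oxygen on C3 would have to form a four-membered ring. C3 is set by the catalyst, which should direct the allyl unit to the Re face of the formyl group, and C2 is set relative to C3 by the E enol ether, whose siloxy group sits equatorial in the chair, so the anti (1S,2R) adduct and hence the trans ring should result. The step needs aldehyde over ketone selectivity, secured because pinacol allylboronates do not add to the aryl methyl ketone at low temperature. It also needs the alkoxide to cyclise faster than it enolises the ketone or is held as a chelated borate, for which the excess fluoride ties up boron and the closure is a five-membered attack on an activated fluoride.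

Step 5
Reactants: 11 (2E)-but-2-enal
Product: 12 (2Z)-2-iodobut-2-enal
Conditions: I2, K2CO3, 4-(dimethylamino)pyridine (20 mol%), THF–H2O, rt
Reagents that add atoms: iodine II
Why: α-Iodination of an enal by conjugate addition of the pyridine, iodination of the enolate and elimination (Morita–Baylis–Hillman-type mechanism); the formyl group stays trans to the methyl group, so iodine is cis to it (Z).

Step 6
Reactants: 12 (2Z)-2-iodobut-2-enal
Product: 13 (2Z)-2-iodobut-2-en-1-ol
Conditions: NaBH4, MeOH, 0 °C
Reagents that add atoms: none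
Why: Borohydride 1,2-reduction of the aldehyde; the alkenyl iodide and the alkene geometry are not touched.

Step 7
Reactants: 13 (2Z)-2-iodobut-2-en-1-ol
Product: 14 (2Z)-2-(hydroxymethyl)but-2-enoic acid
Conditions: CO (1 atm), Pd(OAc)2 (5 mol%), PPh3 (10 mol%), Et3N, DMF–H2O, 60 °C; then dilute HCl
Reagents that add atoms: carbon monoxide [C-]#[O+]; water O
Why: Palladium-catalysed hydroxycarbonylation of an alkenyl iodide (oxidative addition, CO insertion, hydrolysis of the acylpalladium) proceeds with retention of alkene geometry, so the carboxyl group takes the place of iodine cis to the methyl group and the Z acid should result.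

Step 8
Reactants: 14 (2Z)-2-(hydroxymethyl)but-2-enoic acid
Product: 15 (2Z)-2-[(acetyloxy)methyl]but-2-enoic acid
Conditions: Ac2O, pyridine, CH2Cl2, 0 °C to rt; aqueous work-up at pH 3
Reagents that add atoms: acetic anhydride CC(=O)OC(C)=O
Why: Acetylation of the primary allylic alcohol; the carboxyl group is recovered as the free acid on aqueous work-up and the alkene is not touched.

Step 9
Reactants: 15 (2Z)-2-[(acetyloxy)methyl]but-2-enoic acid; 10 1-[(2R,3S)-3-hydroxy-2-(prop-1-en-2-yl)-2,3-dihydro-1-benzofuran-5-yl]ethan-1-one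
Product: 17 (2R,3S)-5-acetyl-2-(prop-1-en-2-yl)-2,3-dihydro-1-benzofuran-3-yl (2Z)-2-[(acetyloxy)methyl]but-2-enoate, via acid chloride 16 (not isolated)
Conditions: 1-chloro-N,N,2-trimethylprop-1-en-1-amine, CH2Cl2, 0 °C; then 10, pyridine, 0 °C to rt
Reagents that add atoms: none
Why: Acid chloride formation under neutral conditions with the α-chloroenamine and acylation of the secondary alcohol with pyridine only (no 4-(dimethylamino)pyridine) should avoid the conjugate addition that isomerises the Z enoate or displaces the allylic acetate; the C3–O bond is not broken, so the configuration at C3 is retained.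

**Compound list**

1 | 5-bromo-2-fluorobenzaldehyde | O=Cc1cc(Br)ccc1F | starting material
2 | 5-(1-ethoxyethenyl)-2-fluorobenzaldehyde | C=C(OCC)c1ccc(F)c(C=O)c1 | intermediate
3 | 5-acetyl-2-fluorobenzaldehyde | CC(=O)c1ccc(F)c(C=O)c1 | intermediate
4 | tert-butyldimethyl(prop-2-yn-1-yloxy)silane | C#CCO[Si](C)(C)C(C)(C)C | starting material
5 | tert-butyldimethyl{[(2E)-2-methyl-3-(4,4,5,5-tetramethyl-1,3,2-dioxaborolan-2-yl)prop-2-en-1-yl]oxy}silane | C/C(CO[Si](C)(C)C(C)(C)C)=C\B1OC(C)(C)C(C)(C)O1 | intermediate
6 | tert-butyldimethyl{[(1E)-2-methyl-3-(4,4,5,5-tetramethyl-1,3,2-dioxaborolan-2-yl)prop-1-en-1-yl]oxy}silane | C/C(CB1OC(C)(C)C(C)(C)O1)=C\O[Si](C)(C)C(C)(C)C | intermediate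
7 | 1-[3-[(1S,2R)-2-{[tert-butyl(dimethyl)silyl]oxy}-3-methyl-1-[(4,4,5,5-tetramethyl-1,3,2-dioxaborolan-2-yl)oxy]but-3-en-1-yl]-4-fluorophenyl]ethan-1-one | CC(=C)[C@@H](O[Si](C)(C)C(C)(C)C)[C@@H](OB1OC(C)(C)C(C)(C)O1)c1cc(C(C)=O)ccc1F | intermediate
8 | tetrabutylammonium (1S,2R)-1-(5-acetyl-2-fluorophenyl)-3-methyl-1-[(4,4,5,5-tetramethyl-1,3,2-dioxaborolan-2-yl)oxy]but-3-en-2-olate | CC(=C)[C@@H]([O-])[C@@H](OB1OC(C)(C)C(C)(C)O1)c1cc(C(C)=O)ccc1F.CCCC[N+](CCCC)(CCCC)CCCC | intermediate
9 | 1-[(2R,3S)-2-(prop-1-en-2-yl)-3-[(4,4,5,5-tetramethyl-1,3,2-dioxaborolan-2-yl)oxy]-2,3-dihydro-1-benzofuran-5-yl]ethan-1-one | C=C(C)[C@H]1Oc2ccc(C(C)=O)cc2[C@@H]1OB3OC(C)(C)C(C)(C)O3 | intermediate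
10 | 1-[(2R,3S)-3-hydroxy-2-(prop-1-en-2-yl)-2,3-dihydro-1-benzofuran-5-yl]ethan-1-one | C=C(C)[C@H]1Oc2ccc(C(C)=O)cc2[C@@H]1O | intermediate
11 | (2E)-but-2-enal | C/C=C/C=O | starting material
12 | (2Z)-2-iodobut-2-enal | C/C=C(\I)C=O | intermediate
13 | (2Z)-2-iodobut-2-en-1-ol | C/C=C(\I)CO | intermediate
14 | (2Z)-2-(hydroxymethyl)but-2-enoic acid | C/C=C(\C(=O)O)CO | intermediate
15 | (2Z)-2-[(acetyloxy)methyl]but-2-enoic acid | C/C=C(\C(=O)O)COC(C)=O | intermediate
16 | (2Z)-2-[(acetyloxy)methyl]but-2-enoyl chloride | C/C=C(\C(Cl)=O)COC(C)=O | intermediate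
17 | (2R,3S)-5-acetyl-2-(prop-1-en-2-yl)-2,3-dihydro-1-benzofuran-3-yl (2Z)-2-[(acetyloxy)methyl]but-2-enoate | C=C(C)[C@H]1Oc2ccc(C(C)=O)cc2[C@@H]1OC(=O)/C(=C\C)COC(C)=O | target

**Step count and risks**

Total steps: 9. Longest linear sequence: 5 (steps 5, 6, 7, 8, 9).

Step 3 is the weakest point. The hydrogen shift may stall on the trisubstituted alkenyl boronate, or deliver the enol ether with poor E/Z control, which would pass straight into the anti/syn ratio of step 4. The fallback sets out from 5 and comes back at 17; it makes the opposite enol ether geometry on purpose and corrects C3 at the end. The Z-selective nickel hydride catalyst from NiCl2(dppb) and LiBHEt3 (THF, rt) should turn 5 into tert-butyldimethyl{[(1Z)-2-methyl-3-(4,4,5,5-tetramethyl-1,3,2-dioxaborolan-2-yl)prop-1-en-1-yl]oxy}silane F1. F1 and aldehyde 3, with the (S)-enantiomer of the phosphoric acid and then Bu4NF as in step 4, should give the syn borate adduct F2, its tetrabutylammonium alkoxide F3 and the cis boryl ether F4. Work-up should then give the cis alcohol 1-[(2R,3R)-3-hydroxy-2-(prop-1-en-2-yl)-2,3-dihydro-1-benzofuran-5-yl]ethan-1-one F5, with C2 already correct. A Mitsunobu esterification of F5 with acid 15 (PPh3, diisopropyl azodicarboxylate, THF, 0 °C) should invert C3 and give 17.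

Step 4 may fail in its second half. The freed alkoxide may be held back as a chelated borate, or be consumed by enolisation and aldol reaction of the methyl ketone, before it cyclises; facial control in the allylboration may also fall short for this ortho-substituted aldehyde. The fallback sets out from 3 and 6 and comes back at 10; it separates the two bond formations. Only the allylboration is run, and aqueous work-up of 7 should give the hydroxy silyl ether 1-[3-[(1S,2R)-2-{[tert-butyl(dimethyl)silyl]oxy}-1-hydroxy-3-methylbut-3-en-1-yl]-4-fluorophenyl]ethan-1-one F6, which can be purified. HF·pyridine in THF should remove the silyl group without base and give the boron-free anti diol 1-[3-[(1S,2R)-1,2-dihydroxy-3-methylbut-3-en-1-yl]-4-fluorophenyl]ethan-1-one F7. K2CO3 in DMF at 50 °C should then close the ring by SNAr to 10.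

Step 9 may suffer isomerisation of the Z enoyl unit to E through reversible conjugate addition, loss of the allylic acetate by SN2' attack, or elimination of the benzylic ester towards the aromatic benzofuran. The fallback sets out from 13 and 10 and comes back at 17; it never passes through an activated free acid. Alcohol 13 is acetylated (Ac2O, pyridine) to (2Z)-2-iodobut-2-en-1-yl acetate F8. Palladium-catalysed alkoxycarbonylation of F8 with alcohol 10 (Pd(OAc)2, PPh3, CO 1 atm, Et3N, DMF, 50 °C) should build the ester carbonyl from CO on the alkenyl carbon with retention of the alkene geometry and give 17.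

**Further compounds**

F1 | step 3 | tert-butyldimethyl{[(1Z)-2-methyl-3-(4,4,5,5-tetramethyl-1,3,2-dioxaborolan-2-yl)prop-1-en-1-yl]oxy}silane | C/C(CB1OC(C)(C)C(C)(C)O1)=C/O[Si](C)(C)C(C)(C)C
F2 | step 3 | 1-[3-[(1R,2R)-2-{[tert-butyl(dimethyl)silyl]oxy}-3-methyl-1-[(4,4,5,5-tetramethyl-1,3,2-dioxaborolan-2-yl)oxy]but-3-en-1-yl]-4-fluorophenyl]ethan-1-one | CC(=C)[C@@H](O[Si](C)(C)C(C)(C)C)[C@H](OB1OC(C)(C)C(C)(C)O1)c1cc(C(C)=O)ccc1F
F3 | step 3 | tetrabutylammonium (1R,2R)-1-(5-acetyl-2-fluorophenyl)-3-methyl-1-[(4,4,5,5-tetramethyl-1,3,2-dioxaborolan-2-yl)oxy]but-3-en-2-olate | CC(=C)[C@@H]([O-])[C@H](OB1OC(C)(C)C(C)(C)O1)c1cc(C(C)=O)ccc1F.CCCC[N+](CCCC)(CCCC)CCCC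
F4 | step 3 | 1-[(2R,3R)-2-(prop-1-en-2-yl)-3-[(4,4,5,5-tetramethyl-1,3,2-dioxaborolan-2-yl)oxy]-2,3-dihydro-1-benzofuran-5-yl]ethan-1-one | C=C(C)[C@H]1Oc2ccc(C(C)=O)cc2[C@H]1OB3OC(C)(C)C(C)(C)O3
F5 | step 3 | 1-[(2R,3R)-3-hydroxy-2-(prop-1-en-2-yl)-2,3-dihydro-1-benzofuran-5-yl]ethan-1-one | C=C(C)[C@H]1Oc2ccc(C(C)=O)cc2[C@H]1O
F6 | step 4 | 1-[3-[(1S,2R)-2-{[tert-butyl(dimethyl)silyl]oxy}-1-hydroxy-3-methylbut-3-en-1-yl]-4-fluorophenyl]ethan-1-one | CC(=C)[C@@H](O[Si](C)(C)C(C)(C)C)[C@@H](O)c1cc(C(C)=O)ccc1F
F7 | step 4 | 1-[3-[(1S,2R)-1,2-dihydroxy-3-methylbut-3-en-1-yl]-4-fluorophenyl]ethan-1-one | CC(=C)[C@@H](O)[C@@H](O)c1cc(C(C)=O)ccc1F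
F8 | step 9 | (2Z)-2-iodobut-2-en-1-yl acetate | C/C=C(\I)COC(C)=O
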